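The runs were computed from invented constants; the scatter is artificial.

Take the starting material as the clock of this row, and hold its turned part against the charge of first nucleophile.

| setting | midnight | birch | alder | ash | larch | elm |
|---|---|---|---|---|---|---|
| starting material | 0.33 M | 0.040 M | 0.12 M | 0.40 M | 1.0 M | 3.0 M |
| first nucleophile | 0.216 M | 0.216 M | 0.216 M | 0.216 M | 0.216 M | 0.216 M |
| second nucleophile | 0.132 M | 0.132 M | 0.132 M | 0.132 M | 0.132 M | 0.132 M |
| remark | run made earlier |  |  |  |  |  |
| time |  | 8.0 h | 8.0 h | 8.0 h | 8.0 h | 8.0 h |

midnight run (percent of the starting material charged)

| time / h | target / % | starting material / % |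
|---|---|---|
| 0.417 | 0.8 | 97.7 |
| 0.833 | 3.7 | 93.9 |
| 1.50 | 5.8 | 90.9 |
| 3.00 | 10.3 | 80.2 |
| 6.00 | 14.1 | 61.1 |

(each reading ± 0.5 percentage points)

- the earlier runs were read with a standard deviation of 0.5 percentage points
- "hardly changes" means that all values lie within two and a half points (for a concentration: within two and a half percent of the largest)

- [target] at the end for birch, alder, ash, larch, elm, in this order
- how that number moves from the first to the last of them (rises all the way / falls, then rises / falls all the way / rises, then falls / hardly changes)

The midnight run gives a ladder of three rungs. The first rung is a lag: by 0.417 h the starting material has lost 2.30 % while target stands at 0.8 %, so, within a scatter of 0.5 percentage points, something unseen seems to stand between them. The next rung takes hours: from 3.00 h to 6.00 h the midnight starting material falls 19 points but target gains 3.8 points, so target is being diverted or consumed as it forms. The last rung these readings show is the loss of starting material itself. Read as first order, it gives 0.0735 h⁻¹ up to 3.00 h and 0.0821 h⁻¹ up to 6.00 h, with no slowing.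

Assuming the value read up to 6.00 h holds at any charge, a flask should turn 48.2 % of its starting material by 8.0 h. That gives 0.449 M, the break charge, the charge of starting material whose turned part equals the charge of first nucleophile. Ash, at 0.40 M, lies under it, so target should still grow with the charge up to there. Larch, at 1.0 M, lies over it, so in larch first nucleophile should become the limiting reagent, the making of target should fade, and the loss of target should go on. The reckoning here therefore expects a rise, then a fall, with the top near ash.

The forecast gives 0.012 M, 0.029 M, 0.048 M, 0.028 M and 9.000 × 10⁻⁴ M, "rises, then falls", and says “ash sits close to the maximum”.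

The flasks give 0.0114 M, 0.0283 M, 0.0538 M, 0.0301 M and 3.65 × 10⁻⁵ M: rises, then falls.

    starting material → intermediate (k = 1.70 × 10⁻⁵ s⁻¹)
    first nucleophile + intermediate → target (k = 0.00470 M⁻¹ s⁻¹)
    second nucleophile + intermediate → other capture product (k = 7.80 × 10⁻⁴ M⁻¹ s⁻¹)
    starting material + target → side product (k = 2.10 × 10⁻⁴ M⁻¹ s⁻¹)
    target ⇌ isomer of the product (K = 1.20, k = 5.90 × 10⁻⁶ s⁻¹)

The row turns at 0.53 M, above the break charge and between ash and larch. Ash, under the break charge, keeps 44 % of its first nucleophile at the end, and larch, over it, keeps 1.3 %. Elm stands at 6.69 times the break charge and keeps 0 %, while 56.4 % of its starting material remains. Of the changes tried on elm, removing the step of starting material with target has the largest single effect: without that step, elm ends with 0.188 M of target.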